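All runs come from a simulation with constants of no real substance, noise included.

I charged a closed, stirred vessel with G and Q, and each Z formed uses one of each.

| flask | G | Q | time |
|---|---|---|---|
| red | 0.800 M | 1.20 M |  |
| ochre | 0.800 M | 2.40 M |  |
| violet | 1.20 M | 1.20 M |  |
| blue | 0.400 M | 2.40 M | 4.5 min |

- red run (time / min: [Z] / M): 0.75: 0.0425; 1.5: 0.1127; 2.2: 0.1894; 3.0: 0.2945; 3.8: 0.3986; 4.5: 0.4831
- ochre run (time / min: [Z] / M): 0.75: 0.0724; 1.5: 0.1942; 2.2: 0.3355; 3.0: 0.4957; 3.8: 0.6224; 4.5: 0.6988
- violet run (time / min: [Z] / M): 0.75: 0.0743; 1.5: 0.2062; 2.2: 0.3737; 3.0: 0.5742; 3.8: 0.7420; 4.5: 0.8571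

(standard deviation of a reading: 0.002 M)

- Overall: G + Q -> Z.
- Constant volume, constant temperature.
- What is held in complexes is read along with the free species.
- "The second partner" is Q.
- An order is taken over about fifteen percent of the charge, up and down.

- order of the initial rate in [Q], near the charge of the red run, the rate being that where two percent of its G are Z
- order of the initial rate in [G], near the charge of the red run, the rate being that where two percent of its G are Z (one fixed amount of Z, the same in the runs compared)
- Z in the blue run at 4.5 min, as a share of the G charged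

I read ochre first. Blue has the same Q charge, so at equal Z the two hold equal Q. I took the fall of ln[G] as the rate per unit of G. It was 0.126 min⁻¹ near Z = 0.0362 M and 0.244 min⁻¹ near Z = 0.133 M. That is about twice, so I took it as autocatalysis.

So I weighed two rates per unit of G: an unassisted rate f and an assisted rate bZ. A line through those readings gave b = 1.21 M⁻¹ min⁻¹ and f = 0.0826 min⁻¹. Their ratio is Z/Zc, where Zc = f/b is the crossover amount, the Z at which the two rates are equal, here 0.0681 M.

In blue, G is the limiting reagent, at 0.400 M against 2.40 M of Q, so I held f and b fixed. Its G charge C equals 5.87 crossover amounts. Adding the two rates gives a closed form: (1 + Z/Zc)/(1 − Z/C) = exp[(f + bC)t]. At 4.5 min this gave 63.3%.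

The forecast gave orders of 0.54 in Q and 1 in G, and 63% for blue, saying “Q−Z matches ochre, so I reuse ochre's f(Z)”. Both reckonings rest on ochre, so their agreement is no check.

The flask gave 0.54, 1.0 and 63.5%. At the same small Z, ochre ran at 1.45 times the red rate with twice the Q.

    G + Q → Z (0.3720 M⁻¹ min⁻¹)
    G + Q + Z → 2 Z (5.148 M⁻² min⁻¹)
    2 Q ⇌ Q2, settled at all times (19.40 M⁻¹)

Blue stood at 3.73 crossover amounts at 4.5 min, so by this reading its assisted rate was then that many times its unassisted rate. I carried Zc to violet, whose first reading gave f = 0.0551 min⁻¹. The same form then gave 1.92 min for a quarter of its G, and violet reached that share at 1.91 min.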